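## Retrosynthetic overview

- The C32 skeleton is cut at the quaternary carbon into two C16 halves: an (E)-alkenylalane (ring half) and a trisubstituted allylic phosphate (open-chain half), joined by an enantioselective SN2′ substitution.
- Open-chain half: (2E,6E)-farnesyl acetate, terminal allylic oxidation, then asymmetric SN2′ methylation to set the (S)-2,3-dimethylbut-3-enyl end.
- Ring half: terminal alkyne from an aldehyde; the side chain (methyl stereocentre bought in) is attached by conjugate addition to an α-methylene ketone; the exocyclic methylene comes from a Wittig reaction.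
- The only ring is never closed in the route: it is the carbocycle of 3,4-dimethylanisole, dearomatised by Birch reduction and made chiral by an amine-catalysed enantioselective alkene isomerisation; a cuprate then builds the gem-dimethyl carbon.

Assumption: 3,4-dimethylanisole, (S)-3-bromo-2-methylpropan-1-ol and (2E,6E)-farnesyl acetate are bought; in steps 2, 10 and 12 the catalyst antipode that gives the drawn configuration is used (sense assigned by analogy, both antipodes accessible).

## Route

Step 1
Reactants: 1 3,4-dimethylanisole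
Product: 3 3,4-dimethylcyclohex-3-en-1-one, via 1-methoxy-4,5-dimethylcyclohexa-1,4-diene 2 (not isolated)
Conditions: Li, NH3 (l), t-BuOH, THF, −78 to −33 °C; then (CO2H)2, MeOH/H2O, rt
Reagents that add atoms: water, O
Why: Birch reduction leaves the methoxy group and both methyl groups on the two surviving alkenes, and mild oxalic acid hydrolysis of the enol ether unmasks the ketone without moving the tetrasubstituted alkene into conjugation (Birch reduction, enol ether hydrolysis), so no stereocentre is formed yet.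

Step 2
Reactants: 3 3,4-dimethylcyclohex-3-en-1-one
Product: 4 (4S)-3,4-dimethylcyclohex-2-en-1-one
Conditions: 9-amino-9-deoxy-epi-cinchona primary amine catalyst (10 mol %), PhCO2H (20 mol %), toluene, rt
Reagents that add atoms: none
Why: Iminium–dienamine catalysis moves the alkene into conjugation while the protonated quinuclidine of the catalyst delivers the γ-proton to one face of the dienamine, which sets C4 as (S) (organocatalytic enantioselective β,γ to α,β isomerisation of Birch-derived cyclohexenones, here stretched to a fully substituted alkene).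

Step 3
Reactants: 4 (4S)-3,4-dimethylcyclohex-2-en-1-one
Product: 8 (4S)-3,3,4-trimethyl-2-methylidenecyclohexan-1-one, via lithium enolate 5 (not isolated), via Mannich base 6 (not isolated), via ammonium iodide 7 (not isolated)
Conditions: Me2CuLi (from MeLi, CuI), Et2O, 0 °C; CH2=NMe2+ I−, THF, −78 °C to rt; MeI, rt; NaHCO3, H2O/CH2Cl2
Reagents that add atoms: lithium dimethylcuprate, [Li+].C[Cu-]C; dimethylmethylideneammonium iodide (Eschenmoser's salt), C=[N+](C)C.[I-]
Why: 1,4-Addition of Me2CuLi creates the gem-dimethyl carbon without touching C4, the regiodefined enolate is aminomethylated by Eschenmoser's salt (Mannich reaction), and elimination of the methiodide gives the α-methylene ketone.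

Step 4
Reactants: 8 (4S)-3,3,4-trimethyl-2-methylidenecyclohexan-1-one; 9 (S)-3-bromo-2-methylpropan-1-ol
Product: 11 (2S,4S)-2-[(3R)-4-hydroxy-3-methylbutyl]-3,3,4-trimethylcyclohexan-1-one, via Grignard reagent 10 (not isolated)
Conditions: 9, MeMgCl (1 equiv), THF, −20 °C; Mg, reflux; then 8, CuBr·SMe2 (10 mol %), THF, −40 °C; NH4Cl (aq); NaOMe, MeOH, rt
Reagents that add atoms: none
Why: Conjugate addition of the Normant-type alkoxide Grignard reagent, mediated by CuBr·SMe2, to the unhindered exocyclic enone attaches the side chain with its (R)-methyl centre taken from 9, and base equilibration of the epimerisable C2 gives the thermodynamically preferred cis diequatorial (2S,4S) ketone.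

Step 5
Reactants: 11 (2S,4S)-2-[(3R)-4-hydroxy-3-methylbutyl]-3,3,4-trimethylcyclohexan-1-one
Product: 12 (2R)-2-methyl-4-[(1R,3S)-2,2,3-trimethyl-6-methylidenecyclohexyl]butan-1-ol
Conditions: Ph3PCH3Br, KOt-Bu (4 equiv each), toluene, 80 °C
Reagents that add atoms: methyltriphenylphosphonium bromide, C[P+](c1ccccc1)(c1ccccc1)c1ccccc1.[Br-]
Why: Wittig methylenation with excess ylide converts the hindered ketone into the exocyclic alkene with no regioisomers, and the basic medium keeps the adjacent ring carbon in the favoured cis configuration.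

Step 6
Reactants: 12 (2R)-2-methyl-4-[(1R,3S)-2,2,3-trimethyl-6-methylidenecyclohexyl]butan-1-ol
Product: 13 (2R)-2-methyl-4-[(1R,3S)-2,2,3-trimethyl-6-methylidenecyclohexyl]butanal
Conditions: PhI(OAc)2, TEMPO (10 mol %), CH2Cl2, rt
Reagents that add atoms: none
Why: The TEMPO oxoammonium oxidation stops at the aldehyde under near-neutral conditions that spare the alkene and the α-stereocentre.

Step 7
Reactants: 13 (2R)-2-methyl-4-[(1R,3S)-2,2,3-trimethyl-6-methylidenecyclohexyl]butanal
Product: 14 (1R,3S)-2,2,3-trimethyl-6-methylidene-1-[(3R)-3-methylpent-4-yn-1-yl]cyclohexane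
Conditions: MeC(O)C(N2)P(O)(OMe)2, K2CO3, MeOH, 0 °C to rt
Reagents that add atoms: dimethyl (1-diazo-2-oxopropyl)phosphonate, COP(=O)(OC)C(=[N+]=[N-])C(C)=O
Why: Seyferth–Gilbert homologation with the Ohira–Bestmann reagent adds one carbon and gives the terminal alkyne under K2CO3/MeOH, mild enough to keep the propargylic centre.

Step 8
Reactants: 15 (2E,6E)-farnesyl acetate
Product: 16 (2E,6E,10E)-12-hydroxy-3,7,11-trimethyldodeca-2,6,10-trien-1-yl acetate
Conditions: SeO2 (0.3 equiv), t-BuOOH, salicylic acid (10 mol %), CH2Cl2, rt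
Reagents that add atoms: tert-butyl hydroperoxide, CC(C)(C)OO
Why: The SeO2/t-BuOOH allylic oxidation (ene reaction, then 2,3-sigmatropic shift) attacks the (E)-methyl of the most electron-rich, terminal trisubstituted alkene and gives the (E)-allylic alcohol.

Step 9
Reactants: 16 (2E,6E,10E)-12-hydroxy-3,7,11-trimethyldodeca-2,6,10-trien-1-yl acetate
Product: 17 (2E,6E,10E)-12-chloro-3,7,11-trimethyldodeca-2,6,10-trien-1-yl acetate
Conditions: PPh3, CCl4, 60 °C
Reagents that add atoms: carbon tetrachloride, ClC(Cl)(Cl)Cl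
Why: Appel chlorination replaces the primary allylic hydroxyl by SN2 displacement without allylic transposition.

Step 10
Reactants: 17 (2E,6E,10E)-12-chloro-3,7,11-trimethyldodeca-2,6,10-trien-1-yl acetate
Product: 19 (2E,6E,10S)-3,7,10,11-tetramethyldodeca-2,6,11-trien-1-ol, via acetate 18 (not isolated)
Conditions: MeMgBr, Cu(O2CC4H3S) (CuTC, 3 mol %), chiral biphenol phosphoramidite (3.3 mol %), CH2Cl2, −78 °C; then K2CO3, MeOH, rt
Reagents that add atoms: methylmagnesium bromide, C[Mg]Br
Why: Asymmetric allylic alkylation of the β-methyl allylic chloride with MeMgBr under CuTC and the phosphoramidite runs SN2′, the ligand choosing the face of C10 to give the (S) centre next to the new 1,1-disubstituted alkene, and in-flask transesterification removes the acetate.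

Step 11
Reactants: 19 (2E,6E,10S)-3,7,10,11-tetramethyldodeca-2,6,11-trien-1-ol
Product: 20 diethyl (2E,6E,10S)-3,7,10,11-tetramethyldodeca-2,6,11-trien-1-yl phosphate
Conditions: (EtO)2P(O)Cl, Et3N, DMAP (cat.), CH2Cl2, 0 °C
Reagents that add atoms: diethyl chlorophosphate, CCOP(=O)(Cl)OCC
Why: O-Phosphorylation of the allylic alcohol installs the leaving group needed for the SN2′ coupling.

Step 12
Reactants: 14 (1R,3S)-2,2,3-trimethyl-6-methylidene-1-[(3R)-3-methylpent-4-yn-1-yl]cyclohexane; 20 diethyl (2E,6E,10S)-3,7,10,11-tetramethyldodeca-2,6,11-trien-1-yl phosphate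
Product: 22 (3S,6E,10S)-3,7,10,11-tetramethyl-3-{(1E,3R)-3-methyl-5-[(1R,3S)-2,2,3-trimethyl-6-methylidenecyclohexyl]pent-1-en-1-yl}dodeca-1,6,11-triene, via alkenylalane 21 (not isolated)
Conditions: 14, i-Bu2AlH, hexanes, 55 °C; then 20, CuCl2·2H2O (5 mol %), chiral sulfonate-bearing imidazolinium salt (5.5 mol %), THF, −15 °C
Reagents that add atoms: none
Why: syn-Hydroalumination gives the (E)-alkenylalane, which the catalyst formed from CuCl2·2H2O and the chiral carbene precursor transfers SN2′ to the γ-carbon of the (E)-phosphate, so the vinyl-bearing quaternary centre is set as (S) under catalyst control (enantioselective allylic substitution with alkenylaluminium reagents).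

## Compound list

1 | 3,4-dimethylanisole | COc1ccc(C)c(C)c1 | starting material
2 | 1-methoxy-4,5-dimethylcyclohexa-1,4-diene | COC1=CCC(C)=C(C)C1 | intermediate
3 | 3,4-dimethylcyclohex-3-en-1-one | O=C1CCC(C)=C(C)C1 | intermediate
4 | (4S)-3,4-dimethylcyclohex-2-en-1-one | O=C1CC[C@H](C)C(C)=C1 | intermediate
5 | lithium (4S)-3,3,4-trimethylcyclohex-1-en-1-olate | [Li+].[O-]C1=CC(C)(C)[C@@H](C)CC1 | intermediate
6 | (4S)-2-[(dimethylamino)methyl]-3,3,4-trimethylcyclohexan-1-one (C2 epimers) | CN(C)CC1C(=O)CC[C@H](C)C1(C)C | intermediate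
7 | trimethyl{[(3S)-2,2,3-trimethyl-6-oxocyclohexyl]methyl}ammonium iodide | C[N+](C)(C)CC1C(=O)CC[C@H](C)C1(C)C.[I-] | intermediate
8 | (4S)-3,3,4-trimethyl-2-methylidenecyclohexan-1-one | C=C1C(=O)CC[C@H](C)C1(C)C | intermediate
9 | (S)-3-bromo-2-methylpropan-1-ol | OC[C@H](C)CBr | starting material
10 | (S)-[3-(chloromagnesiooxy)-2-methylpropyl]magnesium bromide | Cl[Mg]OC[C@H](C)C[Mg]Br | intermediate
11 | (2S,4S)-2-[(3R)-4-hydroxy-3-methylbutyl]-3,3,4-trimethylcyclohexan-1-one | OC[C@H](C)CC[C@@H]1C(=O)CC[C@H](C)C1(C)C | intermediate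
12 | (2R)-2-methyl-4-[(1R,3S)-2,2,3-trimethyl-6-methylidenecyclohexyl]butan-1-ol | OC[C@H](C)CC[C@@H]1C(=C)CC[C@H](C)C1(C)C | intermediate
13 | (2R)-2-methyl-4-[(1R,3S)-2,2,3-trimethyl-6-methylidenecyclohexyl]butanal | O=C[C@H](C)CC[C@@H]1C(=C)CC[C@H](C)C1(C)C | intermediate
14 | (1R,3S)-2,2,3-trimethyl-6-methylidene-1-[(3R)-3-methylpent-4-yn-1-yl]cyclohexane | C#C[C@H](C)CC[C@@H]1C(=C)CC[C@H](C)C1(C)C | intermediate
15 | (2E,6E)-farnesyl acetate | CC(=O)OC/C=C(\C)CC/C=C(\C)CCC=C(C)C | starting material
16 | (2E,6E,10E)-12-hydroxy-3,7,11-trimethyldodeca-2,6,10-trien-1-yl acetate | CC(=O)OC/C=C(\C)CC/C=C(\C)CC/C=C(\C)CO | intermediate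
17 | (2E,6E,10E)-12-chloro-3,7,11-trimethyldodeca-2,6,10-trien-1-yl acetate | CC(=O)OC/C=C(\C)CC/C=C(\C)CC/C=C(\C)CCl | intermediate
18 | (2E,6E,10S)-3,7,10,11-tetramethyldodeca-2,6,11-trien-1-yl acetate | CC(=O)OC/C=C(\C)CC/C=C(\C)CC[C@H](C)C(=C)C | intermediate
19 | (2E,6E,10S)-3,7,10,11-tetramethyldodeca-2,6,11-trien-1-ol | OC/C=C(\C)CC/C=C(\C)CC[C@H](C)C(=C)C | intermediate
20 | diethyl (2E,6E,10S)-3,7,10,11-tetramethyldodeca-2,6,11-trien-1-yl phosphate | CCOP(=O)(OCC)OC/C=C(\C)CC/C=C(\C)CC[C@H](C)C(=C)C | intermediate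
21 | diisobutyl{(1E,3R)-3-methyl-5-[(1R,3S)-2,2,3-trimethyl-6-methylidenecyclohexyl]pent-1-en-1-yl}alane | CC(C)C[Al](CC(C)C)/C=C/[C@H](C)CC[C@@H]1C(=C)CC[C@H](C)C1(C)C | intermediate
22 | CNP0293684.4, (3S,6E,10S)-3,7,10,11-tetramethyl-3-{(1E,3R)-3-methyl-5-[(1R,3S)-2,2,3-trimethyl-6-methylidenecyclohexyl]pent-1-en-1-yl}dodeca-1,6,11-triene | C=C[C@@](C)(/C=C/[C@H](C)CC[C@@H]1C(=C)CC[C@H](C)C1(C)C)CC/C=C(\C)CC[C@H](C)C(=C)C | target

## Step count and risks

Total step count: 12. Longest linear sequence: 8 (steps 1 to 7, then step 12).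

The three steps most likely to fail:

Step 2. The isomerisation has to work on a tetrasubstituted β,γ-alkene, so conversion or enantiomeric excess may be poor. The fallback sets out from 3 and comes back at 4. Compound 3 is equilibrated with DBU to racemic 3,4-dimethylcyclohex-2-en-1-one F1. Lithiated (S)-N,S-dimethyl-S-phenylsulfoximine is added to the carbonyl group, and the adducts that carry the (4S) ring carbon, hydroxy sulfoximine F2, are separated by chromatography. Heating F2 in toluene at 110 °C releases 4 (Johnson resolution through covalent diastereomers instead of asymmetric catalysis).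

Step 10. SN2′ against SN2 attack and the enantioselectivity with MeMgBr on this aliphatic β-methyl allylic chloride are uncertain. The fallback sets out from 16 and comes back at 18, which is then methanolysed to 19 as in step 10. Sharpless epoxidation of 16 with Ti(OiPr)4, D-(−)-diethyl tartrate and t-BuOOH gives epoxy alcohol F3. Me2CuLi opens it at the secondary carbon with inversion to diol F4. 1,1′-Thiocarbonyldiimidazole gives thionocarbonate F5, and P(OMe)3 at reflux (Corey–Winter olefination) turns the diol unit into the 1,1-disubstituted alkene of 18. The stereocentre then comes from the epoxidation, not from the copper catalyst.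

Step 12. The coupling joins two elaborate partners, and the SN2′ selectivity and enantiomer ratio at the quaternary carbon may fall short. The fallback sets out from 19 (with alkenylalane 21 made from 14 as in step 12) and comes back at 22. Sharpless epoxidation of 19 with Ti(OiPr)4, D-(−)-diethyl tartrate and t-BuOOH gives epoxy alcohol F6. The alkenylalane 21 opens F6 at the tertiary carbon with inversion to diol F7. Thionocarbonate F8 is formed with 1,1′-thiocarbonyldiimidazole, and Corey–Winter olefination with P(OMe)3 makes the vinyl group of 22. The quaternary centre is then fixed by the epoxide configuration.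

## Further compounds

F1 | step 2 | racemic 3,4-dimethylcyclohex-2-en-1-one | CC1CCC(=O)C=C1C
F2 | step 2 | (S)-N-methyl-S-{[(4S)-1-hydroxy-3,4-dimethylcyclohex-2-en-1-yl]methyl}-S-phenylsulfoximine (C1 epimers) | OC1(C[S@@](=O)(=NC)c2ccccc2)C=C(C)[C@@H](C)CC1
F3 | step 10 | (2E,6E)-9-[(2R,3R)-3-(hydroxymethyl)-3-methyloxiran-2-yl]-3,7-dimethylnona-2,6-dien-1-yl acetate | CC(=O)OC/C=C(\C)CC/C=C(\C)CC[C@H]1O[C@]1(C)CO
F4 | step 10 | (2E,6E,10S,11S)-11,12-dihydroxy-3,7,10,11-tetramethyldodeca-2,6-dien-1-yl acetate | CC(=O)OC/C=C(\C)CC/C=C(\C)CC[C@H](C)[C@](C)(O)CO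
F5 | step 10 | (2E,6E,8S)-3,7-dimethyl-8-[(4S)-4-methyl-2-thioxo-1,3-dioxolan-4-yl]nona-2,6-dien-1-yl acetate | CC(=O)OC/C=C(\C)CC/C=C(\C)CC[C@H](C)[C@@]1(C)COC(=S)O1
F6 | step 12 | {(2R,3R)-3-methyl-3-[(3E,7S)-4,7,8-trimethylnona-3,8-dien-1-yl]oxiran-2-yl}methanol | OC[C@H]1O[C@]1(C)CC/C=C(\C)CC[C@H](C)C(=C)C
F7 | step 12 | (2S,3R,6E,10S)-3,7,10,11-tetramethyl-3-{(1E,3R)-3-methyl-5-[(1R,3S)-2,2,3-trimethyl-6-methylidenecyclohexyl]pent-1-en-1-yl}dodeca-6,11-diene-1,2-diol | OC[C@@H](O)[C@@](C)(/C=C/[C@H](C)CC[C@@H]1C(=C)CC[C@H](C)C1(C)C)CC/C=C(\C)CC[C@H](C)C(=C)C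
F8 | step 12 | 1,2-thionocarbonate of F7, a 4-substituted 1,3-dioxolane-2-thione | S=C1OC[C@@H](O1)[C@@](C)(/C=C/[C@H](C)CC[C@@H]2C(=C)CC[C@H](C)C2(C)C)CC/C=C(\C)CC[C@H](C)C(=C)C
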